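**Plan**

- Retrosynthesis: remove the two phenol MOM groups; take the vinyl group back to a methyl ester (CH=CH2 ⇐ CHO ⇐ CH2OH ⇐ CO2Me); cut the C4–C5 bond (γ-CH2 of the ketone to C1 of the geranyl unit) and at the same time reconnect C4 to the carbonyl carbon C1, which gives a cyclobutanol; cut the aryl–carbinol bond.
- Enabling feature: carbonyl carbon C1, α-CH2 C2, quaternary β-carbon C3 and γ-CH2 C4 of the aryl ketone are the four ring atoms of a 1-aryl-3,3-disubstituted cyclobutan-1-ol. Its two ring CH2 groups are enantiotopic, and C3 carries no hydrogen.
- Forward: 4-bromoresorcinol bis-MOM ether is lithiated and added to methyl 1-methyl-3-oxocyclobutane-1-carboxylate. The achiral cyclobutanol is opened by chiral Pd with tert-butyl geranyl carbonate; this joins the C10 chain at C4, releases the aryl ketone and sets C3. Ester → CH2OH → CHO → vinyl, then MOM removal.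
- Stereochemistry: (3R) comes from catalyst-controlled choice between the two enantiotopic ring C–C bonds (desymmetrisation); (6E) is carried in from geraniol.
- The vinyl group is kept as an ester through the Pd step so that no alkene sits next to the alkylpalladium.

Key step: step 4

Assumptions: compound 3 is taken as a catalogue building block. The sense of induction of the ligand in step 4 cannot be predicted; both ligand enantiomers are available, and the one that gives (R)-8 is fixed in a pilot run.

Step 1
Reactants: 1 4-bromoresorcinol
Product: 2 1-bromo-2,4-bis(methoxymethoxy)benzene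
Conditions: MOMCl (2.5 equiv), i-Pr2NEt (3 equiv), CH2Cl2, 0 °C → rt
Reagents that add atoms: chloromethyl methyl ether (MOMCl), COCCl
Why: Double O-alkylation of the phenols (Williamson-type ether formation); MOM is chosen because the ortho-MOM ether stabilises the later aryllithium and the groups survive base, palladium, hydride, periodinane and ylide but leave under mild acid.

Step 2
Reactants: 2 1-bromo-2,4-bis(methoxymethoxy)benzene; 3 methyl 1-methyl-3-oxocyclobutane-1-carboxylate
Product: 5 methyl 3-[2,4-bis(methoxymethoxy)phenyl]-3-hydroxy-1-methylcyclobutane-1-carboxylate (hydroxyl cis to the ring methyl and trans to the ester), via aryllithium 4 (not isolated)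
Conditions: n-BuLi (1.05 equiv), THF, −78 °C; then 3, −78 °C; aq NH4Cl; chromatography to separate the two ring diastereomers
Reagents that add atoms: none
Why: Br/Li exchange at −78 °C is fast and the ortho-MOM-chelated aryllithium should add to the strained, electrophilic cyclobutanone far faster than to the α-quaternary methyl ester (organolithium 1,2-addition to a ketone); the product has only ring cis/trans isomerism, little facial bias is expected, and the isomer with hydroxyl trans to the ester, which cannot lactonise, is taken on.

Step 3
Reactants: 6 geraniol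
Product: 7 tert-butyl (2E)-3,7-dimethylocta-2,6-dien-1-yl carbonate (tert-butyl geranyl carbonate)
Conditions: Boc2O, n-Bu4NHSO4 (cat.), 30% aq NaOH, CH2Cl2, 0 °C → rt
Reagents that add atoms: di-tert-butyl dicarbonate (Boc2O), CC(C)(C)OC(=O)OC(=O)OC(C)(C)C
Why: Acylation of the primary allylic alcohol under phase-transfer conditions (carbonate formation) gives the ionisable partner, which on oxidative addition releases CO2 and tert-butoxide, a base without β-hydrogens; the E double bond is not touched.

Step 4
Reactants: 5 methyl 3-[2,4-bis(methoxymethoxy)phenyl]-3-hydroxy-1-methylcyclobutane-1-carboxylate (hydroxyl trans to the ester); 7 tert-butyl geranyl carbonate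
Product: 8 methyl (2R,5E)-2-{2-[2,4-bis(methoxymethoxy)phenyl]-2-oxoethyl}-2,6,10-trimethylundeca-5,9-dienoate
Conditions: Pd2(dba)3·CHCl3 (2.5 mol %), PPFA-type ferrocenyl P,N ligand (6 mol %; enantiomer as fixed by the pilot run), 7 (1.1 equiv), PhMe, 50 °C
Reagents that add atoms: none
Why: Proposed new method: Pd(0) ionises the carbonate to a π-geranylpalladium(II) tert-butoxide with loss of CO2, alkoxide exchange gives a palladium cyclobutanolate, strain-driven β-carbon elimination opens the ring to the aryl ketone and a primary alkylpalladium, and C(sp3)–C(sp3) reductive elimination at the unsubstituted allyl terminus forms the CH2–CH2 bond. The closest known reaction type is the Pd-catalysed enantioselective ring-opening arylation, vinylation and allenylation of tert-cyclobutanols by β-carbon elimination, here extended to an allyl partner, together with the known α-selective, geometry-retaining Pd coupling of geranyl electrophiles with alkyl metals. No ring is closed; the four-membered ring is opened. The quaternary stereocentre is not set by bond formation at that carbon but by desymmetrisation: the chiral ligand on palladium decides which of the two enantiotopic ring C–C bonds of the achiral alcohol is cleaved, and the single relative configuration of 5 makes this choice one absolute configuration. The step needs enantiotopic-bond selectivity (ligand), α- over γ-attack with retention of the E alkene (reductive elimination at the less hindered terminus, faster than syn/anti isomerisation) and C–C over C–O coupling (ring strain lets β-carbon elimination outrun etherification of the hindered tertiary alkoxide). The carbon next to palladium is quaternary, so β-hydride elimination is impossible, and the ester in place of the vinyl group removes any alkene within reach of the alkylpalladium.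

Step 5
Reactants: 8 methyl (2R,5E)-2-{2-[2,4-bis(methoxymethoxy)phenyl]-2-oxoethyl}-2,6,10-trimethylundeca-5,9-dienoate
Product: 10 (3R,6E)-1-[2,4-bis(methoxymethoxy)phenyl]-3-(hydroxymethyl)-3,7,11-trimethyldodeca-6,10-dien-1-one, via lithium enolate 9 (not isolated)
Conditions: LiHMDS (1.2 equiv), THF, −78 °C; then LiAlH4, −78 → 0 °C; Rochelle salt work-up
Reagents that add atoms: none
Why: The aryl ketone has the only enolisable position (the ester is α-quaternary), so LiHMDS turns it into an enolate that hydride does not attack, and LiAlH4 then reduces only the ester to the primary alcohol (ester reduction with in situ enolate protection of a ketone); the quaternary centre keeps its configuration.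

Step 6
Reactants: 10 (3R,6E)-1-[2,4-bis(methoxymethoxy)phenyl]-3-(hydroxymethyl)-3,7,11-trimethyldodeca-6,10-dien-1-one
Product: 11 (2R,5E)-2-{2-[2,4-bis(methoxymethoxy)phenyl]-2-oxoethyl}-2,6,10-trimethylundeca-5,9-dienal
Conditions: Dess–Martin periodinane, pyridine, CH2Cl2, 0 °C → rt
Reagents that add atoms: none
Why: Dess–Martin oxidation of the neopentyl primary alcohol stops at the aldehyde, the competing cyclic hemiketal of the γ-hydroxy ketone is tertiary and cannot be over-oxidised to a lactone, and the aldehyde has no α-hydrogen to epimerise.

Step 7
Reactants: 11 (2R,5E)-2-{2-[2,4-bis(methoxymethoxy)phenyl]-2-oxoethyl}-2,6,10-trimethylundeca-5,9-dienal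
Product: 12 (3R,6E)-1-[2,4-bis(methoxymethoxy)phenyl]-3,7,11-trimethyl-3-vinyldodeca-6,10-dien-1-one
Conditions: Ph3PCH3Br, KOt-Bu, THF, 0 °C; then 11, −78 → 0 °C
Reagents that add atoms: methyltriphenylphosphonium bromide, C[P+](c1ccccc1)(c1ccccc1)c1ccccc1.[Br-]
Why: Wittig methylenation: the unstabilised ylide should take the aldehyde much faster than the electron-rich, ortho-substituted aryl ketone, whose reversible enolisation is harmless, and this turns the former ester carbon into the vinyl group on the intact quaternary centre.

Step 8
Reactants: 12 (3R,6E)-1-[2,4-bis(methoxymethoxy)phenyl]-3,7,11-trimethyl-3-vinyldodeca-6,10-dien-1-one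
Product: 13 (3R,6E)-1-(2,4-dihydroxyphenyl)-3,7,11-trimethyl-3-vinyldodeca-6,10-dien-1-one (target)
Conditions: conc. HCl (cat.), MeOH, 0 °C → rt
Reagents that add atoms: none
Why: Acid-catalysed acetal exchange with methanol removes both MOM groups under conditions mild enough to leave the trisubstituted alkenes, the vinyl group and the β-quaternary ketone untouched.

**Compound list**

1 | 4-bromoresorcinol (4-bromobenzene-1,3-diol) | Oc1ccc(Br)c(O)c1 | starting material
2 | 1-bromo-2,4-bis(methoxymethoxy)benzene | COCOc1ccc(Br)c(OCOC)c1 | intermediate
3 | methyl 1-methyl-3-oxocyclobutane-1-carboxylate | COC(=O)C1(C)CC(=O)C1 | starting material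
4 | [2,4-bis(methoxymethoxy)phenyl]lithium | [Li]c1ccc(OCOC)cc1OCOC | intermediate
5 | methyl 3-[2,4-bis(methoxymethoxy)phenyl]-3-hydroxy-1-methylcyclobutane-1-carboxylate, hydroxyl cis to methyl, trans to ester (achiral) | COC(=O)[C@]1(C)C[C@](O)(c2ccc(OCOC)cc2OCOC)C1 | intermediate
6 | geraniol, (2E)-3,7-dimethylocta-2,6-dien-1-ol | CC(C)=CCC/C(C)=C/CO | starting material
7 | tert-butyl (2E)-3,7-dimethylocta-2,6-dien-1-yl carbonate | CC(C)=CCC/C(C)=C/COC(=O)OC(C)(C)C | intermediate
8 | methyl (2R,5E)-2-{2-[2,4-bis(methoxymethoxy)phenyl]-2-oxoethyl}-2,6,10-trimethylundeca-5,9-dienoate | COC(=O)[C@](C)(CC/C=C(\C)CCC=C(C)C)CC(=O)c1ccc(OCOC)cc1OCOC | intermediate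
9 | lithium (Z)-enolate of 8 at the aryl ketone, (R) at the quaternary carbon | COC(=O)[C@](C)(CC/C=C(\C)CCC=C(C)C)/C=C(\O[Li])c1ccc(OCOC)cc1OCOC | intermediate
10 | (3R,6E)-1-[2,4-bis(methoxymethoxy)phenyl]-3-(hydroxymethyl)-3,7,11-trimethyldodeca-6,10-dien-1-one | OC[C@](C)(CC/C=C(\C)CCC=C(C)C)CC(=O)c1ccc(OCOC)cc1OCOC | intermediate
11 | (2R,5E)-2-{2-[2,4-bis(methoxymethoxy)phenyl]-2-oxoethyl}-2,6,10-trimethylundeca-5,9-dienal | O=C[C@](C)(CC/C=C(\C)CCC=C(C)C)CC(=O)c1ccc(OCOC)cc1OCOC | intermediate
12 | (3R,6E)-1-[2,4-bis(methoxymethoxy)phenyl]-3,7,11-trimethyl-3-vinyldodeca-6,10-dien-1-one | C=C[C@](C)(CC/C=C(\C)CCC=C(C)C)CC(=O)c1ccc(OCOC)cc1OCOC | intermediate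
13 | (3R,6E)-1-(2,4-dihydroxyphenyl)-3,7,11-trimethyl-3-vinyldodeca-6,10-dien-1-one | C=C[C@](C)(CC/C=C(\C)CCC=C(C)C)CC(=O)c1ccc(O)cc1O | target

**Count and risks**

Total step count: 8. Longest linear sequence: 7 (steps 1, 2, 4, 5, 6, 7, 8).

1. Step 4. The alkyl(allyl)palladium may not undergo reductive elimination fast enough, so that O-allylation of the tertiary alkoxide, loss of the geranyl unit as a diene or α-allylation of the product ketone takes over; the two enantiotopic ring bonds may also be told apart poorly. The fallback uses known chemistry, sets the quaternary centre by branch-selective allylic alkylation and brings the aryl group in last. It sets out from aryllithium 4 (made from 2 as in step 2) and commercial (2E,6E)-farnesol. Methyl chloroformate and pyridine should give (2E,6E)-farnesyl methyl carbonate F1. Iridium/chiral phosphoramidite-catalysed allylic alkylation with sodium dimethyl malonate should give the branched dimethyl 2-[(3S,6E)-3,7,11-trimethyldodeca-1,6,10-trien-3-yl]propanedioate F2, which carries the vinyl-bearing quaternary centre. Krapcho demethoxycarbonylation (LiCl, wet DMSO, 150 °C) should give methyl (3R,6E)-3,7,11-trimethyl-3-vinyldodeca-6,10-dienoate F3. MeNH(OMe)·HCl with i-PrMgCl should give the Weinreb amide (3R,6E)-N-methoxy-N,3,7,11-tetramethyl-3-vinyldodeca-6,10-dienamide F4. Addition of 4 at −78 °C should give ketone 12, where the route is rejoined before step 8.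

2. Step 5. Enolisation may be incomplete, so that hydride also attacks the aryl ketone, or the hindered ester may resist reduction at a temperature the enolate tolerates. The fallback gives up chemoselectivity. It sets out from 8: excess LiAlH4 should reduce ketone and ester to (3R,6E)-1-[2,4-bis(methoxymethoxy)phenyl]-3-(hydroxymethyl)-3,7,11-trimethyldodeca-6,10-dien-1-ol F5 (both epimers at the carbinol). One Swern oxidation, in which both hydroxyls are activated before the base is added so that no lactol can form, should give keto aldehyde 11, where the route is rejoined.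

3. Step 2. Facial selectivity in the addition to the cyclobutanone may be poor, so that much of the material ends up as the other ring diastereomer. The fallback makes that isomer productive instead of trying to suppress it. It sets out from 4 and 3 in the same addition. The isomer methyl 3-[2,4-bis(methoxymethoxy)phenyl]-3-hydroxy-1-methylcyclobutane-1-carboxylate with hydroxyl cis to the ester F6 is collected and put through the conditions of step 4 using the ligand enantiomer that gives the (2R) product from F6. This ligand cleaves one of the two enantiotopic ring bonds, which on the diastereomeric alcohol should lead to the same keto ester 8, where the route is rejoined.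

Further compounds
F1 | step 4 | (2E,6E)-farnesyl methyl carbonate | CC(C)=CCC/C(C)=C/CC/C(C)=C/COC(=O)OC
F2 | step 4 | dimethyl 2-[(3S,6E)-3,7,11-trimethyldodeca-1,6,10-trien-3-yl]propanedioate | C=C[C@](C)(CC/C=C(\C)CCC=C(C)C)C(C(=O)OC)C(=O)OC
F3 | step 4 | methyl (3R,6E)-3,7,11-trimethyl-3-vinyldodeca-6,10-dienoate | C=C[C@](C)(CC/C=C(\C)CCC=C(C)C)CC(=O)OC
F4 | step 4 | (3R,6E)-N-methoxy-N,3,7,11-tetramethyl-3-vinyldodeca-6,10-dienamide | C=C[C@](C)(CC/C=C(\C)CCC=C(C)C)CC(=O)N(C)OC
F5 | step 5 | (3R,6E)-1-[2,4-bis(methoxymethoxy)phenyl]-3-(hydroxymethyl)-3,7,11-trimethyldodeca-6,10-dien-1-ol, both carbinol epimers | OC[C@](C)(CC/C=C(\C)CCC=C(C)C)CC(O)c1ccc(OCOC)cc1OCOC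
F6 | step 2 | methyl 3-[2,4-bis(methoxymethoxy)phenyl]-3-hydroxy-1-methylcyclobutane-1-carboxylate, hydroxyl cis to ester (achiral) | COC(=O)[C@]1(C)C[C@@](O)(c2ccc(OCOC)cc2OCOC)C1
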